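**Retrosynthetic overview**

1. Numbering: ring A (chlorinated) a1 C–OMe, a2 C–H, a3 C–CO2H, a4 C–O–aryl, a5 C–OH, a6 C–Cl; ring B b1 C–O–aryl, b2 C–H, b3 C–CH3, b4 C–H, b5 C–OH, b6 C–CO2H.
2. Feature: in ring B the neighbours b6 (carboxyl), b1 (aryloxy), b2 (H) and b3 (methyl) reproduce C3, C4, C5 and C6 of a 6-methyl-2-pyranone-3-carboxylate with the aryl ether on C4, and b4–b5 (CH beside C–O) is the C2 unit of a ketene acetal.
3. Ring B is formed last, from that pyranone and 1,1-dimethoxyethene by [4+2] cycloaddition across C3/C6 (bonds b3–b4 and b5–b6), CO2 extrusion and methanol loss.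
4. The a4–O–b1 ether bond is made earlier, by addition–elimination of a ring A salicylate on the 4-tosyloxypyranone obtained from dimethyl malonate and diketene.
5. Ring A is not constructed: 2-chlororesorcinol supplies a1-O, a6-Cl and a5-O, a4-O comes from a formyl group (Baeyer–Villiger) and the a3 carboxyl from ortho-formylation; BCl3 and then LiOH finish.

Key step: step 11

Remark on the chemistry: the target has no stereocentre; the only stereogenic atoms on the route are the two bridgeheads of the transient cycloadduct 18, which forms as a racemate and loses them on CO2 extrusion.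

**Route**

Step 1
Reactants: 1 2-chlororesorcinol
Product: 3 3-chloro-2,4-dihydroxybenzaldehyde, via aryl iminium chloride 2 (not isolated)
Conditions: POCl3, DMF, MeCN, 0 °C to rt; then H2O, 50 °C
Reagents that add atoms: N,N-dimethylformamide, CN(C)C=O (formyl carbon); water, O (carbonyl oxygen); phosphoryl chloride, O=P(Cl)(Cl)Cl (chloride counter-ion of 2 only)
Why: Vilsmeier–Haack formylation should occur at C4 of the resorcinol (ortho to one hydroxyl, para to the other), since C2 is blocked by chlorine, and hydrolysis of iminium salt 2 gives the aldehyde.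

Step 2
Reactants: 3 3-chloro-2,4-dihydroxybenzaldehyde
Product: 4 3-chloro-2-hydroxy-4-methoxybenzaldehyde
Conditions: MeI (1.1 equiv), KHCO3, DMF, 40 °C
Reagents that add atoms: iodomethane, CI
Why: Regioselective Williamson methylation should take the 4-hydroxyl, which is the more acidic (para to the formyl group) and is not held in the hydrogen bond to the aldehyde that masks the 2-hydroxyl; this sets the a1 methyl ether.

Step 3
Reactants: 4 3-chloro-2-hydroxy-4-methoxybenzaldehyde
Product: 5 3-chloro-4-methoxy-2-(methoxymethoxy)benzaldehyde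
Conditions: MOMCl, iPr2NEt, CH2Cl2, 0 °C to 40 °C
Reagents that add atoms: chloromethyl methyl ether, COCCl
Why: O-Alkylation of the remaining chelated phenol with the small, reactive MOM chloride protects the future a5 hydroxyl as an acetal that survives base, peracid and chlorite.

Step 4
Reactants: 5 3-chloro-4-methoxy-2-(methoxymethoxy)benzaldehyde
Product: 7 3-chloro-4-methoxy-2-(methoxymethoxy)phenol, via aryl formate 6 (not isolated)
Conditions: mCPBA, NaHCO3, CH2Cl2, 0 °C to rt; then K2CO3 (0.2 equiv), MeOH, rt
Reagents that add atoms: 3-chloroperbenzoic acid, O=C(OO)c1cccc(Cl)c1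
Why: In this Baeyer–Villiger (Dakin-type) oxidation the aryl group, made electron-rich by its ortho and para oxygens, should migrate in the Criegee intermediate to give formate 6, and methanolysis releases the a4 phenol while the bicarbonate buffer keeps the MOM acetal intact.

Step 5
Reactants: 7 3-chloro-4-methoxy-2-(methoxymethoxy)phenol
Product: 8 4-chloro-2-hydroxy-5-methoxy-3-(methoxymethoxy)benzaldehyde
Conditions: MgCl2, Et3N, (CH2O)n, MeCN, reflux; aq. NH4Cl work-up
Reagents that add atoms: formaldehyde (from paraformaldehyde), C=O
Why: In the Casnati–Skattebøl ortho-formylation the magnesium phenoxide delivers formaldehyde to the only free ortho position (a3), and the hydroxymethyl intermediate is oxidised by a second formaldehyde through hydride transfer, under basic conditions that leave the MOM ether alone.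

Step 6
Reactants: 8 4-chloro-2-hydroxy-5-methoxy-3-(methoxymethoxy)benzaldehyde
Product: 9 4-chloro-2-hydroxy-5-methoxy-3-(methoxymethoxy)benzoic acid
Conditions: NaClO2, NaH2PO4, 2-methyl-2-butene, t-BuOH/H2O, rt
Reagents that add atoms: sodium chlorite, [Na+].[O-]Cl=O
Why: Pinnick oxidation converts the aldehyde to the acid at about pH 4, which the MOM acetal tolerates, and the alkene scavenger removes hypochlorous acid before it can chlorinate the electron-rich ring.

Step 7
Reactants: 9 4-chloro-2-hydroxy-5-methoxy-3-(methoxymethoxy)benzoic acid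
Product: 10 methyl 4-chloro-2-hydroxy-5-methoxy-3-(methoxymethoxy)benzoate
Conditions: MeI, KHCO3, DMF, rt
Reagents that add atoms: iodomethane, CI
Why: SN2 alkylation of the carboxylate formed with the weak base KHCO3 should give the methyl ester and leave the less acidic, ester-chelated a4 phenol free for the coupling.

Step 8
Reactants: 11 dimethyl malonate; 12 diketene
Product: 14 methyl 4-hydroxy-6-methyl-2-oxo-2H-pyran-3-carboxylate, via acetoacetylmalonate 13 (not isolated)
Conditions: NaH, THF, 0 °C; 12, 0 °C to rt, then reflux; aq. HCl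
Reagents that add atoms: none
Why: C-Acetoacetylation of sodium dimethyl malonate by acyl–oxygen opening of diketene gives triketo diester 13, whose enol oxygen closes onto one ester (six-membered lactonisation with loss of methanol) to give the 4-hydroxy-2-pyranone.

Step 9
Reactants: 14 methyl 4-hydroxy-6-methyl-2-oxo-2H-pyran-3-carboxylate
Product: 15 methyl 6-methyl-4-[(4-methylbenzenesulfonyl)oxy]-2-oxo-2H-pyran-3-carboxylate
Conditions: TsCl, Et3N, CH2Cl2, 0 °C
Reagents that add atoms: 4-toluenesulfonyl chloride, Cc1ccc(S(=O)(=O)Cl)cc1
Why: O-Sulfonylation of the vinylogous acid at the C4 oxygen turns C4 into a doubly activated carbon that bears a leaving group.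

Step 10
Reactants: 10 methyl 4-chloro-2-hydroxy-5-methoxy-3-(methoxymethoxy)benzoate; 15 methyl 6-methyl-4-[(4-methylbenzenesulfonyl)oxy]-2-oxo-2H-pyran-3-carboxylate
Product: 16 methyl 4-[3-chloro-4-methoxy-6-(methoxycarbonyl)-2-(methoxymethoxy)phenoxy]-6-methyl-2-oxo-2H-pyran-3-carboxylate
Conditions: K2CO3, MeCN, 0 °C to rt
Reagents that add atoms: none
Why: The phenoxide of 10 should add to C4 of 15, which is the beta carbon of both the lactone and the ester carbonyl, and expel tosylate (addition–elimination, vinylogous acyl substitution), so the a4–O–b1 bond forms on a non-aromatic carbon without any metal catalysis.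

Step 11
Reactants: 16 methyl 4-[3-chloro-4-methoxy-6-(methoxycarbonyl)-2-(methoxymethoxy)phenoxy]-6-methyl-2-oxo-2H-pyran-3-carboxylate; 17 1,1-dimethoxyethene
Product: 20 methyl 4-chloro-5-methoxy-2-[3-methoxy-2-(methoxycarbonyl)-5-methylphenoxy]-3-(methoxymethoxy)benzoate, via bridged bicyclic lactone 18 (not isolated), via dimethoxycyclohexadiene 19 (not isolated)
Conditions: 17 (excess), toluene, 100–110 °C, sealed tube, acid-free glassware
Reagents that add atoms: none
Why: The electron-poor diene C3=C4–C5=C6 of 16, whose LUMO is lowered by the lactone carbonyl and the C3 ester, should react with the electron-rich ketene acetal 17 in an inverse-electron-demand Diels–Alder reaction that is concerted but strongly asynchronous, with the CH2 carbon of 17 bonding first to C6. Ring B is closed here as the six-membered carbocycle of bridged lactone 18 by an intermolecular [4+2] mode (new bonds C6–CH2 = b3–b4 and C3–C(OMe)2 = b5–b6), after which retro-[4+2] loss of CO2 gives diene 19 and 1,2-elimination of methanol, driven by aromatisation, gives 20. The closest known reaction is the conversion of 2-pyranone-3-carboxylates with 1,1-dimethoxyethene into methyl 2-methoxybenzoates. The two bridgehead stereocentres of 18 are tied to each other by the bicycle, arise as a racemate and disappear on CO2 loss, so no stereocontrol is needed. The step needs regioselectivity (acetal carbon to C3, since the other orientation would put the methoxy group para to the aryloxy group) and chemoselectivity over conjugate addition–elimination at C4; the first is secured by the polarisation of the pyranone, which has its largest LUMO coefficient at C6 and stabilises the developing negative charge on C3 between two carbonyls, and the second by the donor aryloxy group and the fully substituted, hindered C4 together with a non-polar solvent that disfavours a zwitterionic path.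

Step 12
Reactants: 20 methyl 4-chloro-5-methoxy-2-[3-methoxy-2-(methoxycarbonyl)-5-methylphenoxy]-3-(methoxymethoxy)benzoate
Product: 21 methyl 4-chloro-3-hydroxy-2-[3-hydroxy-2-(methoxycarbonyl)-5-methylphenoxy]-5-methoxybenzoate
Conditions: BCl3 (excess), CH2Cl2, −78 to 0 °C; then H2O
Reagents that add atoms: none
Why: BCl3 cleaves the MOM acetal and, through the six-membered boron chelate with the neighbouring ester carbonyl, only the b5 methyl ether, whereas the a1 methyl ether has no carbonyl neighbour and the diaryl ether and the esters should survive at or below 0 °C.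

Step 13
Reactants: 21 methyl 4-chloro-3-hydroxy-2-[3-hydroxy-2-(methoxycarbonyl)-5-methylphenoxy]-5-methoxybenzoate
Product: 22 4-chloro-2-(2-carboxy-3-hydroxy-5-methylphenoxy)-3-hydroxy-5-methoxybenzoic acid (target)
Conditions: LiOH (excess), THF/MeOH/H2O, 50 °C; then aq. HCl, 0 °C, to pH 2
Reagents that add atoms: lithium hydroxide, [Li+].[OH-]
Why: Acyl–oxygen saponification opens the ring A ester readily and the hindered ring B salicylate with help from its ortho phenoxide (intramolecular general-base assistance); the phenoxide-rich ring B is not prone to Smiles migration, excess hydroxide reopens any seven-membered lactone, and cold acidification limits decarboxylation of the 2,6-dioxygenated acid.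

**Compound list**

1 | 2-chlororesorcinol (2-chlorobenzene-1,3-diol) | Oc1cccc(O)c1Cl | starting material
2 | [(3-chloro-2,4-dihydroxyphenyl)methylidene]dimethylammonium chloride | C[N+](C)=Cc1ccc(O)c(Cl)c1O.[Cl-] | intermediate
3 | 3-chloro-2,4-dihydroxybenzaldehyde | O=Cc1ccc(O)c(Cl)c1O | intermediate
4 | 3-chloro-2-hydroxy-4-methoxybenzaldehyde | COc1ccc(C=O)c(O)c1Cl | intermediate
5 | 3-chloro-4-methoxy-2-(methoxymethoxy)benzaldehyde | COCOc1c(C=O)ccc(OC)c1Cl | intermediate
6 | 3-chloro-4-methoxy-2-(methoxymethoxy)phenyl formate | O=COc1ccc(OC)c(Cl)c1OCOC | intermediate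
7 | 3-chloro-4-methoxy-2-(methoxymethoxy)phenol | COCOc1c(O)ccc(OC)c1Cl | intermediate
8 | 4-chloro-2-hydroxy-5-methoxy-3-(methoxymethoxy)benzaldehyde | COCOc1c(O)c(C=O)cc(OC)c1Cl | intermediate
9 | 4-chloro-2-hydroxy-5-methoxy-3-(methoxymethoxy)benzoic acid | COCOc1c(O)c(C(=O)O)cc(OC)c1Cl | intermediate
10 | methyl 4-chloro-2-hydroxy-5-methoxy-3-(methoxymethoxy)benzoate | COCOc1c(O)c(C(=O)OC)cc(OC)c1Cl | intermediate
11 | dimethyl malonate | COC(=O)CC(=O)OC | starting material
12 | diketene (4-methylideneoxetan-2-one) | C=C1CC(=O)O1 | starting material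
13 | dimethyl 2-(3-oxobutanoyl)propanedioate (as its sodium enolate in the flask) | COC(=O)C(C(=O)OC)C(=O)CC(C)=O | intermediate
14 | methyl 4-hydroxy-6-methyl-2-oxo-2H-pyran-3-carboxylate | COC(=O)C1=C(O)C=C(C)OC1=O | intermediate
15 | methyl 6-methyl-4-[(4-methylbenzenesulfonyl)oxy]-2-oxo-2H-pyran-3-carboxylate | COC(=O)C1=C(OS(=O)(=O)c2ccc(C)cc2)C=C(C)OC1=O | intermediate
16 | methyl 4-[3-chloro-4-methoxy-6-(methoxycarbonyl)-2-(methoxymethoxy)phenoxy]-6-methyl-2-oxo-2H-pyran-3-carboxylate | COC(=O)C1=C(Oc2c(C(=O)OC)cc(OC)c(Cl)c2OCOC)C=C(C)OC1=O | intermediate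
17 | 1,1-dimethoxyethene | C=C(OC)OC | starting material
18 | methyl 5-aryloxy-8,8-dimethoxy-1-methyl-3-oxo-2-oxabicyclo[2.2.2]oct-5-ene-4-carboxylate, aryl = 3-chloro-4-methoxy-6-(methoxycarbonyl)-2-(methoxymethoxy)phenyl; racemic, one enantiomer drawn, bridgeheads related by the bicycle | COC(=O)[C@]12C(=O)O[C@](C)(CC1(OC)OC)C=C2Oc1c(C(=O)OC)cc(OC)c(Cl)c1OCOC | intermediate
19 | methyl 2-[3-chloro-4-methoxy-6-(methoxycarbonyl)-2-(methoxymethoxy)phenoxy]-6,6-dimethoxy-4-methylcyclohexa-1,3-diene-1-carboxylate | COC(=O)C1=C(Oc2c(C(=O)OC)cc(OC)c(Cl)c2OCOC)C=C(C)CC1(OC)OC | intermediate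
20 | methyl 4-chloro-5-methoxy-2-[3-methoxy-2-(methoxycarbonyl)-5-methylphenoxy]-3-(methoxymethoxy)benzoate | COC(=O)c1cc(OC)c(Cl)c(OCOC)c1Oc1cc(C)cc(OC)c1C(=O)OC | intermediate
21 | methyl 4-chloro-3-hydroxy-2-[3-hydroxy-2-(methoxycarbonyl)-5-methylphenoxy]-5-methoxybenzoate | COC(=O)c1cc(OC)c(Cl)c(O)c1Oc1cc(C)cc(O)c1C(=O)OC | intermediate
22 | 4-chloro-2-(2-carboxy-3-hydroxy-5-methylphenoxy)-3-hydroxy-5-methoxybenzoic acid | COc1cc(C(=O)O)c(Oc2cc(C)cc(O)c2C(=O)O)c(O)c1Cl | target

**Summary**

Total step count: 13. Longest linear sequence: 11 steps (steps 1–7, then 10–13); the pyranone branch is steps 8–9.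

Steps most likely to fail:

Step 11. The ketene acetal may add to C4 and expel the aryloxide (addition–elimination) instead of cycloadding. The cycloaddition may also be too slow, because the aryloxy donor and the 6-methyl group lower the reactivity of the diene, so that the ketene acetal oligomerises first. The fallback gives up the pyranone construction of ring B and makes the a4–O–b1 bond on a preformed arene. It sets out from phenol 10 and commercial methyl 2,6-dihydroxy-4-methylbenzoate F1. Mono-O-methylation of F1 (MeI, one equivalent, K2CO3, acetone) should give methyl 2-hydroxy-6-methoxy-4-methylbenzoate F2. Triflation (Tf2O, pyridine, CH2Cl2, 0 °C) should give methyl 2-methoxy-4-methyl-6-[(trifluoromethanesulfonyl)oxy]benzoate F3. Palladium-catalysed C–O coupling of F3 with 10 (Pd(OAc)2, 2-di-tert-butylphosphino-2',4',6'-triisopropylbiphenyl, K3PO4, toluene, 100 °C) returns to the route at 20.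

Step 10. The hindered phenoxide may attack the sulfur of the enol tosylate (sulfonyl transfer), which returns 14 and tosylates the phenol. The fallback uses an electrophile without a sulfonyl centre. It sets out from 14, which is chlorinated (POCl3, Et3N, 60 °C) to methyl 4-chloro-6-methyl-2-oxo-2H-pyran-3-carboxylate F4. Displacement of chloride from F4 by the phenoxide of 10 (K2CO3, MeCN, rt) returns to the route at 16.

Step 13. Saponification of the ring B ester, which has two ortho substituents and sits beside a phenoxide, may stall, and the 2,6-dioxygenated acid may decarboxylate under forcing conditions. The fallback inverts the end game, so that the ester is hydrolysed while b5 is still a methyl ether. It sets out from 20, which is saponified (KOH, aq. EtOH, reflux) to 4-chloro-2-(2-carboxy-3-methoxy-5-methylphenoxy)-5-methoxy-3-(methoxymethoxy)benzoic acid F5. BCl3 (CH2Cl2, −78 to 0 °C) then removes the MOM group and, through the carboxyl chelate, the b5 methyl ether of F5, and returns to the route at target 22.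

**Further compounds**

F1 | step 11 | methyl 2,6-dihydroxy-4-methylbenzoate | COC(=O)c1c(O)cc(C)cc1O
F2 | step 11 | methyl 2-hydroxy-6-methoxy-4-methylbenzoate | COC(=O)c1c(O)cc(C)cc1OC
F3 | step 11 | methyl 2-methoxy-4-methyl-6-[(trifluoromethanesulfonyl)oxy]benzoate | COC(=O)c1c(OC)cc(C)cc1OS(=O)(=O)C(F)(F)F
F4 | step 10 | methyl 4-chloro-6-methyl-2-oxo-2H-pyran-3-carboxylate | COC(=O)C1=C(Cl)C=C(C)OC1=O
F5 | step 13 | 4-chloro-2-(2-carboxy-3-methoxy-5-methylphenoxy)-5-methoxy-3-(methoxymethoxy)benzoic acid | COCOc1c(Cl)c(OC)cc(C(=O)O)c1Oc1cc(C)cc(OC)c1C(=O)O
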